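The earlier runs and the new flask are calculated from invented constants; the scatter is artificial.

If a flask's rate fades faster than its product accounts for, the fraction of starting material left has to be reckoned on its own.

| setting | winter | spring | dusk | autumn | dawn |
|---|---|---|---|---|---|
| starting material | 150 mM | 90.0 mM | 150 mM | 150 mM | 150 mM |
| coupling partner | 180 mM | 120 mM | 180 mM | 180 mM | 180 mM |
| catalyst | 12.0 mM | 12.0 mM | 24.0 mM | 12.0 mM | 55.0 mM |
| product |  |  |  | 75.0 mM |  |
| time |  |  |  |  | 3.1 h |

| winter run: time / h | winter run: [product] / mM | spring run: time / h | spring run: [product] / mM | dusk run: time / h | dusk run: [product] / mM | autumn run: time / h | autumn run: [product] / mM |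
|---|---|---|---|---|---|---|---|
| 0.39 | 15.9 | 0.39 | 5.2 | 0.39 | 26.0 | 0.39 | 90.1 |
| 0.78 | 21.0 | 0.78 | 9.3 | 0.78 | 37.2 | 0.78 | 96.0 |
| 1.2 | 27.1 | 1.2 | 11.8 | 1.2 | 44.3 | 1.2 | 101.4 |
| 1.6 | 27.9 | 1.6 | 13.8 | 1.6 | 46.7 | 1.6 | 104.8 |
| 1.9 | 29.7 | 1.9 | 15.2 | 1.9 | 46.0 | 1.9 | 104.5 |
| 2.3 | 30.6 | 2.3 | 14.4 | 2.3 | 48.7 | 2.3 | 106.1 |
| 2.7 | 32.8 | 2.7 | 14.9 | 2.7 | 50.6 | 2.7 | 105.4 |
| 3.1 | 30.3 | 3.1 | 17.1 | 3.1 | 49.6 | 3.1 | 105.1 |

(readings scatter by 1 mM)

- Overall: starting material + coupling partner -> product, with catalyst as catalyst.
- Constant volume, constant temperature.
- "The second partner" is coupling partner.
- An order is taken over about fifteen percent of the charge, up and down.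

1. how the opening rate goes with [catalyst] round the charge of the winter run: the exponent of the rate at two percent of starting material gone to product
2. product in the dawn run at 3.1 h, as a share of the starting material charged

- The winter run makes 15.9 mM of product by 0.39 h, an average rate of 40.8 mM h⁻¹ over that stretch, and levels off near 31.2 mM, the mean of its last 3 readings.
- Added product leaves the outcome about where it was: the autumn run, charged with 75.0 mM of it, gains 30.5 mM by the mean of its last 3 readings, against 31.2 mM in the winter run.
- The product made in the winter run accounts for a factor of 0.654 on the rate, taking first order in each partner, yet the rate falls to within scatter of zero, so a further loss is at work.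
- With 24.0 mM of catalyst against the 12.0 mM of the winter run, the dusk run levels off near 49.6 mM. These plateaus do not separate a dying catalyst from a loss of starting material, and this reckoning takes the loss of starting material as its working picture.
- Let f, the fraction of starting material left, fall as exp(−(a+b)t), a pseudo-first-order picture with the partner held steady. Here a is the fraction of starting material going to product per hour, b the fraction lost per hour to routes that give no product, and the rate of product formation is proportional to a times f.
- Once f has faded, product made over starting material lost otherwise equals a/b, whatever the clock says. For the winter run this reads 0.263, the split ratio a/b, a selectivity factor; for the dusk run it reads 0.495. With b taken equal in both runs, a goes with catalyst at an order of 0.911, read from scattered plateaus.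
- The first winter reading against the winter plateau gives a+b of 1.82 h⁻¹, so hardly any of f would stand in the winter picture at 3.1 h. The dawn run, with its larger a, is taken as finished by then. Its split ratio, carried with that order to 55.0 mM of catalyst, is 1.05, so this reckoning gives the dawn run a share a/(a+b) of 51.3%.
- The forecast gives 0.8 for the order and 50% for the share, on the view that “the catalyst must be dying”, which differs from the reckoning above.

    catalyst + starting material + coupling partner → product + catalyst (176.0 L² mol⁻² h⁻¹)
    2 starting material → homo dimer (4.068 L mol⁻¹ h⁻¹)
    starting material → decomposed substrate (0.7308 h⁻¹)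

- The dawn run gives 51.2% and the order is 1.1, 1.38 times the forecast's, while the fit with main steps alone gave 65.0% for the dawn run. Carried to the spring run, whose coupling partner charge is 120 mM, the split ratio taken in proportion from the winter run's 180 mM becomes 0.175. On the spring run's 90.0 mM of starting material that gives 13.4 mM of product, and the last 3 spring readings average 15.5 mM.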